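**Retrosynthetic overview**

- Feature: ring A (O1–C2(=O)–C3–C4–C5) is a 1,4-dioxygenated γ-lactone whose carbinol carbon C5 carries a 2-methylprop-1-enyl group. C5 with that group is therefore prenol at the aldehyde level, and C4, C3 (with its exocyclic carbon) and the acyl carbon C2 are a 2-carboxyallyl unit.
- Ring A is made first by iridium-catalysed transfer-hydrogenative 2-(methoxycarbonyl)allylation of prenol with in situ lactonisation (bonds C4–C5 and O1–C2, stereocentre C5).
- The exocyclic methylene on C3 is then exchanged by cross-metathesis with a terminal alkene cut from farnesol (terminal epoxide, periodate cleavage, methylenation), which sets the E-alkylidene.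
- Desilylation and MnO2 oxidation give the dienal, and the last C=C bond, to the butenolide (ring B), is made by Horner–Wadsworth–Emmons olefination.
- Ring order: ring A in step 3; ring B is bought intact and attached last.

Key step: step 3

Assumption: in this catalyst family the (S)-bisphosphine is taken to direct the allyl carbon to the Si face of aryl and alkenyl aldehydes, which for prenal gives the (S)-lactone. If a first run shows the opposite sense, (R)-SEGPHOS is used and nothing else changes.

**Route**

Step 1
Reactants: 1 methyl acrylate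
Product: 2 methyl 2-(hydroxymethyl)acrylate
Conditions: 37% aq. HCHO, DABCO (1 equiv), 1,4-dioxane/H2O (1:1), rt
Reagents that add atoms: formaldehyde, C=O
Why: Morita–Baylis–Hillman reaction, in which DABCO adds conjugately to the acrylate, the ammonium enolate is hydroxymethylated by formaldehyde and the amine is expelled again, aqueous dioxane being a medium in which this hydroxymethylation is known to run cleanly.

Step 2
Reactants: 2 methyl 2-(hydroxymethyl)acrylate
Product: 3 methyl 2-[(methoxycarbonyloxy)methyl]acrylate
Conditions: ClCO2Me, pyridine, CH2Cl2, 0 °C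
Reagents that add atoms: methyl chloroformate, COC(=O)Cl
Why: O-acylation of a primary alcohol by a chloroformate, with pyridine as a base too weakly nucleophilic to attack the acrylate in an SN2' sense.

Step 3
Reactants: 4 prenol (3-methylbut-2-en-1-ol); 3 methyl 2-[(methoxycarbonyloxy)methyl]acrylate
Product: 7 (S)-3-methylidene-5-(2-methylprop-1-en-1-yl)dihydrofuran-2(3H)-one, via prenal 5 (not isolated), via methyl (S)-4-hydroxy-6-methyl-2-methylidenehept-5-enoate 6 (not isolated)
Conditions: [Ir(cod)Cl]2 (2.5 mol %), (S)-SEGPHOS (5 mol %), 4-chloro-3-nitrobenzoic acid (10 mol %), Cs2CO3 (20 mol %), 3 (2 equiv), THF, 70 °C, sealed tube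
Reagents that add atoms: none
Why: The trivalent iridium alkoxide of 4 undergoes β-hydride elimination to prenal 5 and an iridium hydride; base-assisted loss of acid returns monovalent iridium, which ionises carbonate 3 (CO2 and methoxide leave) to the ortho-cyclometallated C,O-benzoate 2-(methoxycarbonyl)allyl complex of trivalent iridium, a nucleophilic allyl. Its σ-allyl form adds to the coordinated aldehyde through a closed chair-like six-membered transition state, forming C4–C5, and alkoxide exchange with fresh 4 releases hydroxy ester 6 and restarts the cycle. Ring A then closes by 5-exo-trig acyl substitution of the C5 alkoxide on the methyl ester with loss of methanol, which also removes the secondary allylic alcohol from the reach of re-oxidation. The closest known reaction type is the iridium-catalysed enantioselective 2-(alkoxycarbonyl)allylation of primary alcohols, allylic ones included, by C–C bond-forming transfer hydrogenation. The C5 stereocentre is set by the C2-symmetric bisphosphine on the cyclometallated metal, which exposes the Si face of the aldehyde to the allyl carbon and so gives S. The step needs 1,2-addition without conjugate reduction or redox isomerisation of the allylic alcohol, and this is secured by the β,β-disubstituted enal, which is present only transiently and has no enolisable position towards C5.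

Step 4
Reactants: 8 (2E,6E)-farnesol
Product: 9 (2E,6E)-farnesyl tert-butyldiphenylsilyl ether
Conditions: TBDPSCl, imidazole, CH2Cl2, 0 °C to rt
Reagents that add atoms: tert-butyldiphenylsilyl chloride, CC(C)(C)[Si](Cl)(c1ccccc1)c1ccccc1
Why: Imidazole-promoted silylation of a primary allylic alcohol, the TBDPS group being chosen because it should survive the acidic periodate step later.

Step 5
Reactants: 9 (2E,6E)-farnesyl tert-butyldiphenylsilyl ether
Product: 10 (6E,10E)-3-bromo-12-(tert-butyldiphenylsilyloxy)-2,6,10-trimethyldodeca-6,10-dien-2-ol (racemic at C3)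
Conditions: NBS (1.05 equiv), THF/H2O (3:1), 0 °C
Reagents that add atoms: N-bromosuccinimide, O=C1CCC(=O)N1Br; water, O
Why: Terminal-selective bromohydrin formation, in which the exposed, most electron-rich isopropylidene alkene of the polyene is bromonium-activated in aqueous THF and opened by water at the tertiary carbon, the new centre being irrelevant because it is destroyed in step 7.

Step 6
Reactants: 10 the bromohydrin
Product: 11 (2E,6E)-10,11-epoxyfarnesyl tert-butyldiphenylsilyl ether (racemic)
Conditions: K2CO3, MeOH, rt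
Reagents that add atoms: none
Why: Intramolecular Williamson etherification, the tertiary alkoxide displacing the neighbouring secondary bromide to close the epoxide.

Step 7
Reactants: 11 the epoxide
Product: 12 (4E,8E)-10-(tert-butyldiphenylsilyloxy)-4,8-dimethyldeca-4,8-dienal
Conditions: H5IO6 (1.2 equiv), THF/Et2O, 0 °C
Reagents that add atoms: none
Why: Periodic acid opens the trisubstituted epoxide to the glycol and cleaves it in the same flask (Malaprade glycol cleavage), giving the aldehyde and acetone while the trisubstituted alkenes and the TBDPS ether should be untouched in the short, cold reaction.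

Step 8
Reactants: 12 the aldehyde
Product: 13 tert-butyl{[(2E,6E)-3,7-dimethylundeca-2,6,10-trien-1-yl]oxy}diphenylsilane
Conditions: Ph3PCH3Br, KN(SiMe3)2, THF, 0 °C; then 12, 0 °C to rt
Reagents that add atoms: methyltriphenylphosphonium bromide, C[P+](c1ccccc1)(c1ccccc1)c1ccccc1.[Br-]
Why: Wittig methylenation of an unhindered aliphatic aldehyde with the non-stabilised ylide.

Step 9
Reactants: 7 (S)-3-methylidene-5-(2-methylprop-1-en-1-yl)dihydrofuran-2(3H)-one; 13 the terminal alkene
Product: 14 (S,E)-3-[(4E,8E)-10-(tert-butyldiphenylsilyloxy)-4,8-dimethyldeca-4,8-dien-1-ylidene]-5-(2-methylprop-1-en-1-yl)dihydrofuran-2(3H)-one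
Conditions: RuCl2(H2IMes)(=CH-C6H4-2-OiPr) (second-generation Hoveyda–Grubbs catalyst, 5 mol %), 2,6-dichloro-1,4-benzoquinone (10 mol %), 13 (2 equiv), CH2Cl2, 40 °C
Reagents that add atoms: none
Why: Olefin cross-metathesis of an α-methylene γ-butyrolactone with a monosubstituted alkene, a known pairing that should give the more stable E-alkylidene (chain trans to the carbonyl), the hindered trisubstituted alkenes staying out of the reaction and the quinone suppressing ruthenium hydride-mediated migration of the exocyclic alkene into ring A.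

Step 10
Reactants: 14 the silyl ether
Product: 15 (S,E)-3-[(4E,8E)-10-hydroxy-4,8-dimethyldeca-4,8-dien-1-ylidene]-5-(2-methylprop-1-en-1-yl)dihydrofuran-2(3H)-one
Conditions: Bu4NF, AcOH (1:1), THF, 0 °C to rt
Reagents that add atoms: none
Why: Fluoride-mediated desilylation, buffered with acetic acid so that the alkylidene lactone is not exposed to basic fluoride or alkoxide.

Step 11
Reactants: 15 the allylic alcohol
Product: 16 (2E,6E)-3,7-dimethyl-10-[(S,E)-5-(2-methylprop-1-en-1-yl)-2-oxodihydrofuran-3(2H)-ylidene]deca-2,6-dienal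
Conditions: MnO2 (activated, excess), CH2Cl2, rt
Reagents that add atoms: none
Why: Manganese dioxide oxidation, selective for the allylic alcohol and neutral enough to keep the 2E geometry and the C5 centre of ring A.

Step 12
Reactants: 17 4-(bromomethyl)furan-2(5H)-one
Product: 18 diethyl [(5-oxo-2,5-dihydrofuran-3-yl)methyl]phosphonate
Conditions: P(OEt)3 (neat), 110 °C
Reagents that add atoms: triethyl phosphite, CCOP(OCC)OCC
Why: Michaelis–Arbuzov reaction of a primary allylic bromide, driven by loss of volatile bromoethane.

Step 13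
Reactants: 16 the dienal; 18 the butenolide phosphonate
Product: 19 (S,E)-3-[(4E,8E,10E)-4,8-dimethyl-11-(5-oxo-2,5-dihydrofuran-3-yl)undeca-4,8,10-trien-1-ylidene]-5-(2-methylprop-1-en-1-yl)dihydrofuran-2(3H)-one (CNP0187251.1)
Conditions: 18, LiN(SiMe3)2 (1.0 equiv), THF, −78 °C; then 16, −78 to 0 °C
Reagents that add atoms: none
Why: Horner–Wadsworth–Emmons olefination with a vinylogous, ester-stabilised phosphonate anion that is pre-formed so no free base meets the aldehyde or ring A, reacts at its phosphorus-bearing carbon and should give the E-alkene, as the acyclic 4-phosphonocrotonates do.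

**Compound list**

1 | methyl acrylate | C=CC(=O)OC | starting material
2 | methyl 2-(hydroxymethyl)acrylate | C=C(CO)C(=O)OC | intermediate
3 | methyl 2-[(methoxycarbonyloxy)methyl]acrylate | C=C(COC(=O)OC)C(=O)OC | intermediate
4 | prenol (3-methylbut-2-en-1-ol) | CC(C)=CCO | starting material
5 | prenal (3-methylbut-2-enal) | CC(C)=CC=O | intermediate
6 | methyl (S)-4-hydroxy-6-methyl-2-methylidenehept-5-enoate | CC(C)=C[C@@H](O)CC(=C)C(=O)OC | intermediate
7 | (S)-3-methylidene-5-(2-methylprop-1-en-1-yl)dihydrofuran-2(3H)-one | CC(C)=C[C@@H]1CC(=C)C(=O)O1 | intermediate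
8 | (2E,6E)-farnesol | CC(C)=CCC/C(C)=C/CC/C(C)=C/CO | starting material
9 | (2E,6E)-farnesyl tert-butyldiphenylsilyl ether | CC(C)=CCC/C(C)=C/CC/C(C)=C/CO[Si](c1ccccc1)(c1ccccc1)C(C)(C)C | intermediate
10 | (6E,10E)-3-bromo-12-(tert-butyldiphenylsilyloxy)-2,6,10-trimethyldodeca-6,10-dien-2-ol, racemic at C3 | CC(C)(O)C(Br)CC/C(C)=C/CC/C(C)=C/CO[Si](c1ccccc1)(c1ccccc1)C(C)(C)C | intermediate
11 | (2E,6E)-10,11-epoxyfarnesyl tert-butyldiphenylsilyl ether, racemic | CC1(C)OC1CC/C(C)=C/CC/C(C)=C/CO[Si](c1ccccc1)(c1ccccc1)C(C)(C)C | intermediate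
12 | (4E,8E)-10-(tert-butyldiphenylsilyloxy)-4,8-dimethyldeca-4,8-dienal | O=CCC/C(C)=C/CC/C(C)=C/CO[Si](c1ccccc1)(c1ccccc1)C(C)(C)C | intermediate
13 | tert-butyl{[(2E,6E)-3,7-dimethylundeca-2,6,10-trien-1-yl]oxy}diphenylsilane | C=CCC/C(C)=C/CC/C(C)=C/CO[Si](c1ccccc1)(c1ccccc1)C(C)(C)C | intermediate
14 | (S,E)-3-[(4E,8E)-10-(tert-butyldiphenylsilyloxy)-4,8-dimethyldeca-4,8-dien-1-ylidene]-5-(2-methylprop-1-en-1-yl)dihydrofuran-2(3H)-one | CC(C)=C[C@@H]1C/C(=C\CC/C(C)=C/CC/C(C)=C/CO[Si](c2ccccc2)(c2ccccc2)C(C)(C)C)C(=O)O1 | intermediate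
15 | (S,E)-3-[(4E,8E)-10-hydroxy-4,8-dimethyldeca-4,8-dien-1-ylidene]-5-(2-methylprop-1-en-1-yl)dihydrofuran-2(3H)-one | CC(C)=C[C@@H]1C/C(=C\CC/C(C)=C/CC/C(C)=C/CO)C(=O)O1 | intermediate
16 | (2E,6E)-3,7-dimethyl-10-[(S,E)-5-(2-methylprop-1-en-1-yl)-2-oxodihydrofuran-3(2H)-ylidene]deca-2,6-dienal | CC(C)=C[C@@H]1C/C(=C\CC/C(C)=C/CC/C(C)=C/C=O)C(=O)O1 | intermediate
17 | 4-(bromomethyl)furan-2(5H)-one | BrCC1=CC(=O)OC1 | starting material
18 | diethyl [(5-oxo-2,5-dihydrofuran-3-yl)methyl]phosphonate | CCOP(=O)(CC1=CC(=O)OC1)OCC | intermediate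
19 | (S,E)-3-[(4E,8E,10E)-4,8-dimethyl-11-(5-oxo-2,5-dihydrofuran-3-yl)undeca-4,8,10-trien-1-ylidene]-5-(2-methylprop-1-en-1-yl)dihydrofuran-2(3H)-one | CC(C)=C[C@@H]1C/C(=C\CC/C(C)=C/CC/C(C)=C/C=C/C2=CC(=O)OC2)C(=O)O1 | target

**Step count**

Total: 13 steps. Longest linear sequence: 9 steps (steps 4–11 and 13, from farnesol). The ring A branch is 7 steps (1–3, 9–11, 13).

**Steps most likely to fail**

1. Step 9 (cross-metathesis). The 1,1-disubstituted, electron-poor methylene of 7 may turn over slowly, so that ruthenium hydride-mediated migration of the alkene into ring A, scrambling at the trisubstituted alkenes or poor E/Z control compete. The fallback makes the alkylidene by aldol condensation; it sets out from 4 and 12 and comes back at 14.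
   - Prenol 4 with allyl acetate under the same iridium catalyst ([Ir(cod)Cl]2, (S)-SEGPHOS, 4-chloro-3-nitrobenzoic acid, Cs2CO3, THF) should give (S)-6-methylhepta-1,5-dien-4-ol F1.
   - 9-BBN, then NaOH/H2O2, should hydroborate only the monosubstituted alkene to give (S)-6-methylhept-5-ene-1,4-diol F2.
   - TEMPO/PhI(OAc)2 should oxidise the primary alcohol and close (S)-5-(2-methylprop-1-en-1-yl)dihydrofuran-2(3H)-one F3.
   - Its lithium enolate (LiN(iPr)2, THF, −78 °C) should add to aldehyde 12 to give the β-hydroxy lactone (5S)-3-[(4E,8E)-10-(tert-butyldiphenylsilyloxy)-1-hydroxy-4,8-dimethyldeca-4,8-dien-1-yl]-5-(2-methylprop-1-en-1-yl)dihydrofuran-2(3H)-one F4 as a diastereomer mixture.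
   - MsCl/Et3N should give the corresponding mesylate F5, and DBU should eliminate it by E1cB to the more stable E-alkylidene 14, which continues with step 10.

2. Step 13 (Horner–Wadsworth–Emmons olefination). The base may remove a ring proton next to the lactone oxygen of 18 instead of the phosphonate proton, leading to vinylogous aldol addition, or it may attack the base-sensitive alkylidene lactone; geometric control at the new alkene may also be incomplete. The fallback forms the butenolide–vinyl bond by cross-coupling under neutral conditions; it sets out from 16 and comes back at 19.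
   - Chromium-mediated stannyl-olefination of the aldehyde (Takai type; Bu3SnCHBr2, CrCl2 as the divalent chromium reductant, LiI, THF/DMF) should give the (E)-dienylstannane tributyl{(1E,3E,7E)-4,8-dimethyl-11-[(S,E)-5-(2-methylprop-1-en-1-yl)-2-oxodihydrofuran-3(2H)-ylidene]undeca-1,3,7-trien-1-yl}stannane F6.
   - Stille coupling of F6 with commercial 4-bromofuran-2(5H)-one (Pd2(dba)3, AsPh3, NMP, rt to 50 °C) should give 19.

3. Step 3 (key step). Dehydrogenation of prenol may be slow, enantiofacial control on the small alkenyl aldehyde may be incomplete, or the hydroxy ester may lactonise only partly. The fallback runs the same bond formation from the aldehyde oxidation level with a different metal; it sets out from 5 (bought, or made from 4 with MnO2) and comes back at 7.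
   - Catalytic asymmetric Nozaki–Hiyama–Kishi-type 2-(ethoxycarbonyl)allylation of prenal with ethyl 2-(bromomethyl)acrylate (CrCl2 in catalytic amount, a chiral carbazole bis(oxazoline) ligand, Mn powder, Me3SiCl, THF), followed by desilylation on work-up, should give ethyl (S)-4-hydroxy-6-methyl-2-methylidenehept-5-enoate F7.
   - F7 should close to 7 with a catalytic amount of K2CO3 in THF.

**Further compounds**

F1 | step 9 | (S)-6-methylhepta-1,5-dien-4-ol | CC(C)=C[C@@H](O)CC=C
F2 | step 9 | (S)-6-methylhept-5-ene-1,4-diol | CC(C)=C[C@@H](O)CCCO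
F3 | step 9 | (S)-5-(2-methylprop-1-en-1-yl)dihydrofuran-2(3H)-one | CC(C)=C[C@@H]1CCC(=O)O1
F4 | step 9 | (5S)-3-[(4E,8E)-10-(tert-butyldiphenylsilyloxy)-1-hydroxy-4,8-dimethyldeca-4,8-dien-1-yl]-5-(2-methylprop-1-en-1-yl)dihydrofuran-2(3H)-one, diastereomer mixture | CC(C)=C[C@@H]1CC(C(O)CC/C(C)=C/CC/C(C)=C/CO[Si](c2ccccc2)(c2ccccc2)C(C)(C)C)C(=O)O1
F5 | step 9 | methanesulfonate of F4 | CC(C)=C[C@@H]1CC(C(OS(C)(=O)=O)CC/C(C)=C/CC/C(C)=C/CO[Si](c2ccccc2)(c2ccccc2)C(C)(C)C)C(=O)O1
F6 | step 13 | tributyl{(1E,3E,7E)-4,8-dimethyl-11-[(S,E)-5-(2-methylprop-1-en-1-yl)-2-oxodihydrofuran-3(2H)-ylidene]undeca-1,3,7-trien-1-yl}stannane | CC(C)=C[C@@H]1C/C(=C\CC/C(C)=C/CC/C(C)=C/C=C/[Sn](CCCC)(CCCC)CCCC)C(=O)O1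
F7 | step 3 | ethyl (S)-4-hydroxy-6-methyl-2-methylidenehept-5-enoate | CC(C)=C[C@@H](O)CC(=C)C(=O)OCC
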